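| flask | substrate | first nucleophile | second nucleophile | temperature | remark | time |
|---|---|---|---|---|---|---|
| violet | 0.020 M | 2.5 equiv | 5 equiv | 0 °C | run made earlier |  |
| grey | 0.028 M | 2.5 equiv | 5 equiv | 11 °C | run made earlier |  |
| ochre | 0.044 M | 2.5 equiv | 5 equiv | 0 °C | run made earlier |  |
| Saturday's | 0.020 M | 2.50 equiv (in portions, 3, over 6.0 h) | 5.00 equiv | 5 °C | first portion at the start, last at 6.0 h | 8.0 h |
| Thursday's | 0.020 M | 2.50 equiv (fed, over 6.0 h) | 5.00 equiv |  | the addition at −25 °C, then warmed to 5 °C; the feed brings no volume worth counting | 8.0 h |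
| Monday's | 0.020 M | 2.50 equiv (fed, over 6.0 h) | 5.00 equiv | 5 °C | all else is in the flask from the start; the feed brings no volume worth counting | 8.0 h |
| Friday's | 0.020 M (fed, over 40 min) | 2.50 equiv | 5.00 equiv | 5 °C | all else is in the flask from the start; the feed brings no volume worth counting | 8.0 h |
| Sunday's | 0.020 M (fed, over 6.0 h) | 2.50 equiv | 5.00 equiv | 5 °C | all else is in the flask from the start; the feed brings no volume worth counting | 8.0 h |

- violet (time / h: target / %): 0.833: 29.4; 1.50: 38.4; 2.50: 38.6; 3.00: 39.3; 4.00: 38.8; 5.00: 37.8
- grey (time / h: target / %): 0.500: 33.7; 1.50: 31.0; 3.00: 25.5; 4.00: 21.3; 6.00: 16.2; 8.00: 13.1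
- ochre (time / h: target / %): 0.500: 27.7; 1.50: 42.5; 3.00: 44.4; 4.00: 43.4; 6.00: 46.2; 8.00: 44.1

(scatter of a reading: 1 percentage point)

- in percentages every species weighs as the substrate in it: one side product counts as two
- for target the idle adduct is counted in
- steps thought possible: substrate -> intermediate; first nucleophile + intermediate <-> target; second nucleophile + intermediate -> other capture product; intermediate -> solvolysis product; second nucleophile + target <-> idle adduct; substrate + intermediate -> side product

- the best flask by amount of target, in percent of the substrate charged; "all alike" if 1.5 percentage points covers them all (Saturday's / Thursday's / Monday's / Friday's / Sunday's / all alike)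
- amount of target at the end, in percent of the substrate charged, Saturday's
- amount of target at the end, in percent of the substrate charged, Thursday's
- amount of target at the end, in percent of the substrate charged, Monday's
- amount of target at the end, in percent of the substrate charged, Friday's
- amount of target at the end, in percent of the substrate charged, Sunday's

- Target in the grey run fell from 33.7 % of the charge at 0.500 h to 13.1 % at 8.00 h, while the violet run went from 39.3 % at 3.00 h to 37.8 % at 5.00 h.
- I read both falls as a pseudo-first-order leak of target: 0.126 h⁻¹ at 11 °C and 0.0195 h⁻¹ at 0 °C. The violet figure is rough: its fall of 1.5 percentage points stands against a scatter of 1 point.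
- Their geometric mean gave 0.0495 h⁻¹ for 5 °C. Its inverse, 20.2 h, is the leak life of target.
- The second time is the sitting time, the hours target stands at 5 °C after forming. I took the share surviving as the exponential of minus sitting time over leak life.
- I took the fresh target as 37.6 % of the charge, the mean of the violet reading and the first grey reading carried back to time zero.
- Friday's target sits 7.67 h on average, so I reckoned 25.7 %. Sunday's sits 5.00 h, so I reckoned 29.4 %.
- For Thursday's I counted 2.00 h, the hours after the cold addition, because the leak read slower at 0 °C than at 11 °C. I assumed the substrate waits in the cold and gives the same fresh target, which no run shows. That gave 34.1 %, my highest, so my choice differed from the forecast's. I made no figure for Saturday's or Monday's.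
- The forecast said Sunday's: Saturday's 12.5 %, Thursday's 30 %, Monday's 3.5 %, Friday's 29 %, Sunday's 32 %. Its ground for Sunday's was “later formation means less decay”.
- The flasks gave Saturday's 10.1 %, Thursday's 33.2 %, Monday's 2.77 %, Friday's 25.0 % and Sunday's 29.5 %, so Thursday's stood highest.

    substrate → intermediate (k = 0.00130 s⁻¹, Ea = 76.0 kJ mol⁻¹)
    first nucleophile + intermediate ⇌ target (K = 16.0 M⁻¹, k = 0.0140 M⁻¹ s⁻¹, Ea = 44.0 kJ mol⁻¹, ΔH = −90.0 kJ mol⁻¹)
    second nucleophile + intermediate → other capture product (k = 0.00620 M⁻¹ s⁻¹, Ea = 42.0 kJ mol⁻¹)
    intermediate → solvolysis product (k = 4.90 × 10⁻⁴ s⁻¹, Ea = 93.0 kJ mol⁻¹)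
    second nucleophile + target ⇌ idle adduct, settled at all times (K = 400 M⁻¹, ΔH = −6.00 kJ mol⁻¹)
    substrate + intermediate → side product (k = 0.00180 M⁻¹ s⁻¹, Ea = 65.0 kJ mol⁻¹)
    (constants at 5 °C)

- In Thursday's flask, half of the target-forming turnover was done by 6.14 h, against a feed ending at 6.0 h. That midpoint leaves 1.86 h at 5 °C, or 0.0919 of the leak life, against 0.380 reckoned for Friday's flask.
- The flask Thursday's left until 20 h has 12.0 h more to leak, so the leak life takes 33.2 % down to 18.3 %. The computed flask holds 17.2 %.

The data stem from a simulated flask on assumed constants, and the scatter is random.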